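Follow the rate the flask still owes.

| flask | substrate | coupling partner | time |
|---|---|---|---|
| Wednesday's | 100 mM | 150 mM |  |
| Monday's | 50.0 mM | 100 mM |  |
| Saturday's | 100 mM | 300 mM |  |
| Thursday's | 100 mM | 150 mM | 52 min |

| run | time / min | [target] / mM |
|---|---|---|
| Wednesday's run | 0.75 | 2.9 |
| Wednesday's run | 2.3 | 6.4 |
| Wednesday's run | 4.4 | 13.0 |
| Wednesday's run | 6.9 | 17.5 |
| Wednesday's run | 9.9 | 21.1 |
| Wednesday's run | 13 | 23.8 |
| Wednesday's run | 17 | 25.6 |
| Wednesday's run | 21 | 27.5 |
| Monday's run | 0.75 | 1.1 |
| Monday's run | 2.3 | 2.2 |
| Monday's run | 4.4 | 3.8 |
| Monday's run | 6.9 | 5.4 |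
| Monday's run | 9.9 | 7.1 |
| Monday's run | 13 | 7.3 |
| Monday's run | 17 | 8.8 |
| Monday's run | 21 | 10.1 |
| Saturday's run | 0.75 | 7.2 |
| Saturday's run | 2.3 | 17.3 |
| Saturday's run | 4.4 | 28.0 |
| Saturday's run | 6.9 | 36.2 |
| Saturday's run | 9.9 | 42.9 |
| Saturday's run | 13 | 46.3 |
| Saturday's run | 17 | 49.4 |
| Saturday's run | 21 | 48.9 |

(readings scatter by 0.5 mM)

* apparent order in [substrate] of the starting rate, round the charge of the Wednesday's run (the rate where two percent of its substrate have turned into target) (one fixed amount of target, the same in the runs compared)
* apparent order in [coupling partner] of the starting rate, round the charge of the Wednesday's run (the rate where two percent of its substrate have turned into target)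
* target in the Thursday's run at 52 min, as a share of the substrate charged

- Overall: substrate + coupling partner -> target.
- Constant volume, constant temperature.
- Readings of a species count what is bound in complexes too.
- "The second partner" is coupling partner.
- An order is taken over about fifteen percent of the charge, up and down.

Start with Saturday's run against Wednesday's. At the same substrate charge the coupling partner doubles, and the mean rate up to the second reading grows enough to give an order of 1.43. Monday's run changes both charges at once and its early readings are low against the scatter, so take the substrate order as one for now. Wednesday's mean rate over that same stretch is 2.78 mM min⁻¹.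

Now freeze this law and give it what remains in Wednesday's run at 21 min, where c(target) reads 27.5 mM. With substrate and coupling partner reduced one for one, it gives 1.51 mM min⁻¹. But Wednesday's readings from 13 min to 21 min climb at a mean of 0.462 mM min⁻¹, less than that. Call the gap between the two rates, per mM of target held, the loss ceiling: 0.0380 min⁻¹.

Thursday's run repeats Wednesday's charge, so two extremes can be solved in the head. If the gap belongs to substrate or coupling partner, target simply stays, near 27.5 % of the substrate charged. If the gap is all target's own loss and formation stops at 21 min, target decays at the ceiling to 8.46 %. Wednesday's run is still climbing, so formation has not stopped, and you commit to the middle: 18.0 %.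

The forecast gives orders of 0.97 in substrate and 1.4 in coupling partner and, higher than your figure, 30.6 % for Thursday's run, holding that “by 52 min it should be at equilibrium”.

The flask gives orders of 1.1 in substrate and 1.5 in coupling partner, and 22.9 % for Thursday's run.

    2 coupling partner ⇌ reagent dimer, settled at all times (3.800 M⁻¹)
    substrate + reagent dimer → target + coupling partner (1.212 M⁻¹ min⁻¹)
    2 coupling partner → lost reagent (0.2748 M⁻¹ min⁻¹)
    target → decomposed product (0.01884 min⁻¹)

Thursday's 22.9 % at 52 min stands below the 27.5 % read in Wednesday's run at 21 min, so target itself is going. Its turning into decomposed product is one reason: Thursday's flask without that step reaches 45.5 %. The logarithm of the ratio of that share to Thursday's, spread over 52 min, gives a mean loss constant of 0.0132 min⁻¹, below the loss ceiling of 0.0380 min⁻¹.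

The readings stem from a simulated flask with made-up constants, and the scatter is random.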